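## Retrosynthetic overview

1. Last disconnection: the γ-lactone. Its C2–O bond (with C1–C15 in the same event) is cut to a macrocyclic (1E,3E)-diene acetate and 2-bromoacrylic acid; forward, carboxylate C–O bond formation on a π-allylpalladium closes the lactone and fixes C2.
2. The 14-membered carbocycle is cut at C1=C2 to an acyclic ene–diene (ring-closing metathesis); the diene terminus comes from the farnesyl head carbon (deacetylation, MnO2, Wittig).
3. The C11/C12 oxirane and the C13 oxygen come from tartrate-controlled epoxidation of a (13R)-allylic alcohol, made by iridium-catalysed allylation of 12-hydroxyfarnesyl acetate (SeO2 oxidation of farnesyl acetate).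
4. Ring order: oxirane (step 3), 14-membered carbocycle (step 8), γ-lactone (step 9).

Assumptions:
- Locants in the Why lines and in the names of the macrocycles are cembrane locants of the target: C1/C2 ring-fusion carbons (C2 bears the lactone oxygen), C3=C4 and C7=C8 ring alkenes, C11/C12 epoxide, C13 acetoxy carbon, C14 ring CH2, C15 lactone α-carbon, C16 carbonyl, C17 exocyclic CH2. Acyclic intermediates carry their own IUPAC locants.
- The sense of induction of the chiral catalysts in steps 2 and 9 is taken as written; if a test run shows the opposite sense, the antipodal ligand is used with no other change.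

## Route

Step 1
Reactants: 1 (2E,6E)-3,7,11-trimethyldodeca-2,6,10-trien-1-yl acetate ((E,E)-farnesyl acetate)
Product: 2 (2E,6E,10E)-12-hydroxy-3,7,11-trimethyldodeca-2,6,10-trien-1-yl acetate
Conditions: SeO2 (10 mol%), t-BuOOH (70% aq., 3 equiv), salicylic acid (10 mol%), CH2Cl2, 0 °C to rt
Reagents that add atoms: tert-butyl hydroperoxide, CC(C)(C)OO
Why: Selenium dioxide allylic oxidation (ene reaction, then [2,3]-sigmatropic shift) attacks the most electron-rich terminal trisubstituted alkene and oxidises its (E)-methyl group, which installs the future C13 oxygen without creating a stereocentre and leaves the acetate-deactivated 2,3-alkene alone.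

Step 2
Reactants: 2 (2E,6E,10E)-12-hydroxy-3,7,11-trimethyldodeca-2,6,10-trien-1-yl acetate; 3 allyl acetate
Product: 5 (2E,6E,10E,12R)-12-hydroxy-3,7,11-trimethylpentadeca-2,6,10,14-tetraen-1-yl acetate, via aldehyde 4 (not isolated)
Conditions: [Ir(cod)Cl]2 (2.5 mol%), (R)-Cl,MeO-BIPHEP (5 mol%), Cs2CO3 (20 mol%), 3-nitrobenzoic acid (10 mol%), 3 (3 equiv), THF, 100 °C, sealed tube
Reagents that add atoms: none
Why: Krische transfer-hydrogenative carbonyl allylation, in which the cyclometallated iridium benzoate dehydrogenates the primary allylic alcohol to enal 4 and the allyliridium formed from 3 adds through a closed chair transition state to the Re face, setting the carbinol carbon (C12 of 5, C13 of the target) as R while the trisubstituted allylic acetate ionises too slowly to interfere.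

Step 3
Reactants: 5 (2E,6E,10E,12R)-12-hydroxy-3,7,11-trimethylpentadeca-2,6,10,14-tetraen-1-yl acetate
Product: 6 (2E,6E)-9-[(2R,3R)-3-[(1R)-1-hydroxybut-3-en-1-yl]-3-methyloxiran-2-yl]-3,7-dimethylnona-2,6-dien-1-yl acetate
Conditions: Ti(OiPr)4 (15 mol%), D-(−)-diisopropyl tartrate (20 mol%), t-BuOOH (2 equiv, anhydrous), 4 Å MS, CH2Cl2, −20 °C
Reagents that add atoms: tert-butyl hydroperoxide, CC(C)(C)OO
Why: Sharpless asymmetric epoxidation in the matched sense, where D-(−)-tartrate and the (R)-carbinol (erythro preference from A(1,2) strain) direct oxygen to the same face of the only allylic-alcohol alkene, setting both oxirane carbons (target C11 R and C12, the latter named R here and S once the neighbouring oxygen is acetylated) while the minor 12S alcohol reacts slowly and is left behind.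

Step 4
Reactants: 6 (2E,6E)-9-[(2R,3R)-3-[(1R)-1-hydroxybut-3-en-1-yl]-3-methyloxiran-2-yl]-3,7-dimethylnona-2,6-dien-1-yl acetate
Product: 7 (2E,6E)-9-[(2R,3R)-3-[(1R)-1-hydroxybut-3-en-1-yl]-3-methyloxiran-2-yl]-3,7-dimethylnona-2,6-dien-1-ol
Conditions: K2CO3 (0.3 equiv), MeOH, 0 °C
Reagents that add atoms: none
Why: Base-catalysed transesterification removes the primary allylic acetate, and Payne rearrangement is not expected because the carbinol oxygen would have to attack the fully substituted oxirane carbon.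

Step 5
Reactants: 7 (2E,6E)-9-[(2R,3R)-3-[(1R)-1-hydroxybut-3-en-1-yl]-3-methyloxiran-2-yl]-3,7-dimethylnona-2,6-dien-1-ol
Product: 8 (2E,6E)-9-[(2R,3R)-3-[(1R)-1-hydroxybut-3-en-1-yl]-3-methyloxiran-2-yl]-3,7-dimethylnona-2,6-dienal
Conditions: MnO2 (15 equiv), CH2Cl2, rt
Reagents that add atoms: none
Why: MnO2 oxidises only the allylic primary alcohol to the (E)-enal, because the secondary alcohol next to the oxirane is no longer allylic.

Step 6
Reactants: 8 (2E,6E)-9-[(2R,3R)-3-[(1R)-1-hydroxybut-3-en-1-yl]-3-methyloxiran-2-yl]-3,7-dimethylnona-2,6-dienal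
Product: 9 (1R)-1-[(2S,3R)-3-[(3E,7E)-3,7-dimethyl-9-oxonona-3,7-dien-1-yl]-2-methyloxiran-2-yl]but-3-en-1-yl acetate
Conditions: Ac2O (1.5 equiv), pyridine, DMAP (5 mol%), CH2Cl2, 0 °C to rt
Reagents that add atoms: acetic anhydride, CC(=O)OC(C)=O
Why: DMAP-catalysed acylation of the hindered secondary alcohol installs the acetate of the target with retention at carbon, the neighbouring oxirane carbon changing its descriptor from R to S only through the priority rules.

Step 7
Reactants: 9 (1R)-1-[(2S,3R)-3-[(3E,7E)-3,7-dimethyl-9-oxonona-3,7-dien-1-yl]-2-methyloxiran-2-yl]but-3-en-1-yl acetate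
Product: 10 (1R)-1-[(2S,3R)-3-[(3E,7E)-3,7-dimethyldeca-3,7,9-trien-1-yl]-2-methyloxiran-2-yl]but-3-en-1-yl acetate
Conditions: Ph3PCH3Br (1.3 equiv), NaN(SiMe3)2 (1.2 equiv), THF, −78 to 0 °C
Reagents that add atoms: methyltriphenylphosphonium bromide, C[P+](c1ccccc1)(c1ccccc1)c1ccccc1.[Br-]
Why: Wittig methylenation converts the enal into the terminal 1,3-diene without touching the (E)-trisubstituted alkene, the ylide reacting with the aldehyde much faster than with the acetate at low temperature.

Step 8
Reactants: 10 (1R)-1-[(2S,3R)-3-[(3E,7E)-3,7-dimethyldeca-3,7,9-trien-1-yl]-2-methyloxiran-2-yl]but-3-en-1-yl acetate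
Product: 11 (1E,3E,7E,11R,12S,13R)-11,12-epoxy-4,8,12-trimethylcyclotetradeca-1,3,7-trien-13-yl acetate
Conditions: second-generation Grubbs catalyst RuCl2(=CHPh)(H2IMes)(PCy3) (10 mol%), CH2Cl2 (1 mM), 40 °C
Reagents that add atoms: none
Why: Ring-closing metathesis between the only two monosubstituted alkenes closes the 14-membered carbocycle at C1=C2 with loss of ethylene, the trisubstituted alkenes being inert and the conjugated (1E,3E)-diene the thermodynamically preferred geometry.

Step 9
Reactants: 11 (1E,3E,7E,11R,12S,13R)-11,12-epoxy-4,8,12-trimethylcyclotetradeca-1,3,7-trien-13-yl acetate; 12 2-bromoprop-2-enoic acid (2-bromoacrylic acid)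
Product: 13 (1S,2S,3E,7E,11R,12S,13R)-13-acetoxy-11,12-epoxycembra-3,7,15(17)-trien-16,2-olide
Conditions: Pd2(dba)3 (5 mol%), (S)-t-BuPHOX (12 mol%), Ag2CO3 (1.0 equiv), 12 (1.5 equiv), MeCN, 50 °C
Reagents that add atoms: none
Why: Proposed new method: zerovalent palladium inserts into the C–Br bond of the silver carboxylate of 12, the alkenylpalladium adds syn to the less substituted diene terminus C1 (C1–C15 bond) to give a cationic π-allylpalladium over C2–C4, and the tethered carboxylate attacks C2 from the face opposite palladium (the only terminus that gives a five-membered ring) to form the lactone C2–O bond, so that net anti addition across the (E)-C1=C2 alkene gives the cis ring fusion with (E)-C3=C4 retained while the chiral P,N ligand selects the diene face (1S,2S); the closest known reaction type is the palladium-catalysed heteroannulation of 1,3-dienes by organic halides carrying an oxygen nucleophile (Larock annulation), not shown for a macrocyclic, unsymmetrical internal diene with control of both new stereocentres.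

## Compound list

1 | (2E,6E)-3,7,11-trimethyldodeca-2,6,10-trien-1-yl acetate ((E,E)-farnesyl acetate) | CC(=O)OC/C=C(\C)CC/C=C(\C)CCC=C(C)C | starting material
2 | (2E,6E,10E)-12-hydroxy-3,7,11-trimethyldodeca-2,6,10-trien-1-yl acetate | CC(=O)OC/C=C(\C)CC/C=C(\C)CC/C=C(\C)CO | intermediate
3 | allyl acetate (prop-2-en-1-yl acetate) | C=CCOC(C)=O | starting material
4 | (2E,6E,10E)-3,7,11-trimethyl-12-oxododeca-2,6,10-trien-1-yl acetate | CC(=O)OC/C=C(\C)CC/C=C(\C)CC/C=C(\C)C=O | intermediate
5 | (2E,6E,10E,12R)-12-hydroxy-3,7,11-trimethylpentadeca-2,6,10,14-tetraen-1-yl acetate | CC(=O)OC/C=C(\C)CC/C=C(\C)CC/C=C(\C)[C@H](O)CC=C | intermediate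
6 | (2E,6E)-9-[(2R,3R)-3-[(1R)-1-hydroxybut-3-en-1-yl]-3-methyloxiran-2-yl]-3,7-dimethylnona-2,6-dien-1-yl acetate | CC(=O)OC/C=C(\C)CC/C=C(\C)CC[C@H]1O[C@]1(C)[C@H](O)CC=C | intermediate
7 | (2E,6E)-9-[(2R,3R)-3-[(1R)-1-hydroxybut-3-en-1-yl]-3-methyloxiran-2-yl]-3,7-dimethylnona-2,6-dien-1-ol | OC/C=C(\C)CC/C=C(\C)CC[C@H]1O[C@]1(C)[C@H](O)CC=C | intermediate
8 | (2E,6E)-9-[(2R,3R)-3-[(1R)-1-hydroxybut-3-en-1-yl]-3-methyloxiran-2-yl]-3,7-dimethylnona-2,6-dienal | O=C/C=C(\C)CC/C=C(\C)CC[C@H]1O[C@]1(C)[C@H](O)CC=C | intermediate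
9 | (1R)-1-[(2S,3R)-3-[(3E,7E)-3,7-dimethyl-9-oxonona-3,7-dien-1-yl]-2-methyloxiran-2-yl]but-3-en-1-yl acetate | O=C/C=C(\C)CC/C=C(\C)CC[C@H]1O[C@]1(C)[C@H](OC(C)=O)CC=C | intermediate
10 | (1R)-1-[(2S,3R)-3-[(3E,7E)-3,7-dimethyldeca-3,7,9-trien-1-yl]-2-methyloxiran-2-yl]but-3-en-1-yl acetate | C=C/C=C(\C)CC/C=C(\C)CC[C@H]1O[C@]1(C)[C@H](OC(C)=O)CC=C | intermediate
11 | (1E,3E,7E,11R,12S,13R)-11,12-epoxy-4,8,12-trimethylcyclotetradeca-1,3,7-trien-13-yl acetate | CC(=O)O[C@@H]1C/C=C/C=C(\C)CC/C=C(\C)CC[C@H]2O[C@]12C | intermediate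
12 | 2-bromoprop-2-enoic acid (2-bromoacrylic acid) | C=C(Br)C(=O)O | starting material
13 | (1S,2S,3E,7E,11R,12S,13R)-13-acetoxy-11,12-epoxycembra-3,7,15(17)-trien-16,2-olide (14-membered carbocycle cis-fused at C1/C2 to an α-methylene-γ-butyrolactone) | C=C1C(=O)O[C@H]2/C=C(\C)CC/C=C(\C)CC[C@H]3O[C@]3(C)[C@H](OC(C)=O)C[C@@H]12 | target

## Step count and risks

Total step count: 9. Longest linear sequence: 9 steps (1 to 13); 3 and 12 are bought.

The three steps most likely to fail:

Step 9, the proposed annulation. The diene face, the site of carbopalladation (C1 against C4) and outer-sphere against inner-sphere C–O bond formation are untested on a macrocycle, and zerovalent palladium can re-ionise the allylic lactone. The fallback uses known chemistry, sets out from 9 and returns at 13. Cross-metathesis of the terminal alkene of 9 with methyl 2-(bromomethyl)acrylate (second-generation Hoveyda–Grubbs catalyst RuCl2(=CH-C6H4-2-OiPr)(H2IMes), CH2Cl2, 40 °C) gives methyl (2Z,5R)-5-acetoxy-2-(bromomethyl)-5-[(2S,3R)-3-[(3E,7E)-3,7-dimethyl-9-oxonona-3,7-dien-1-yl]-2-methyloxiran-2-yl]pent-2-enoate F1. Slow addition of F1 to CrCl2 in THF (4 Å MS, rt, 2 mM) gives the allylchromium, which adds through C1 to the enal carbon C2 in a chair transition state (Nozaki–Hiyama-type intramolecular allylation, syn adduct); the chromium alkoxide closes the cis-lactone in the flask to 13.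

Step 8, the ring-closing metathesis. The catalyst may be held on the conjugated diene, oligomers may form, and a (1Z)-isomer would lead to the trans-lactone in step 9. The fallback sets out from 9, returns at 13 and closes the ring by carbonyl allylboration instead of metathesis. Cross-metathesis of 9 with methyl 2-[(4,4,5,5-tetramethyl-1,3,2-dioxaborolan-2-yl)methyl]prop-2-enoate (same ruthenium catalyst) gives methyl (2E,5R)-5-acetoxy-5-[(2S,3R)-3-[(3E,7E)-3,7-dimethyl-9-oxonona-3,7-dien-1-yl]-2-methyloxiran-2-yl]-2-[(4,4,5,5-tetramethyl-1,3,2-dioxaborolan-2-yl)methyl]pent-2-enoate F2. Heating F2 in toluene (80 °C, 2 mM) effects intramolecular allylboration of the enal through a chair transition state to methyl 2-[(1S,2S,3E,7E,11R,12S,13R)-13-acetoxy-11,12-epoxy-4,8,12-trimethyl-2-[(4,4,5,5-tetramethyl-1,3,2-dioxaborolan-2-yl)oxy]cyclotetradeca-3,7-dien-1-yl]prop-2-enoate F3, which lactonises with loss of the boron methoxide to 13.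

Step 2, the iridium-catalysed allylation. The α-methyl enal 4 is a hindered acceptor, the allylic acetate may react at 100 °C, and the sense of induction must be confirmed. The fallback sets out from 2 and returns at 6. MnO2 (CH2Cl2, rt) gives aldehyde 4, now isolated. Zinc-mediated Barbier allylation (allyl bromide, Zn, THF/aq. NH4Cl, 0 °C), which spares the acetate, gives the racemic alcohol, that is 5 together with (2E,6E,10E,12S)-12-hydroxy-3,7,11-trimethylpentadeca-2,6,10,14-tetraen-1-yl acetate F4. The conditions of step 3, stopped near 50% conversion, then act as a Sharpless kinetic resolution: 5 is epoxidised to 6 and unreacted F4 is separated.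

Further compounds
F1 | step 9 | methyl (2Z,5R)-5-acetoxy-2-(bromomethyl)-5-[(2S,3R)-3-[(3E,7E)-3,7-dimethyl-9-oxonona-3,7-dien-1-yl]-2-methyloxiran-2-yl]pent-2-enoate | O=C/C=C(\C)CC/C=C(\C)CC[C@H]1O[C@]1(C)[C@H](OC(C)=O)C/C=C(\CBr)C(=O)OC
F2 | step 8 | methyl (2E,5R)-5-acetoxy-5-[(2S,3R)-3-[(3E,7E)-3,7-dimethyl-9-oxonona-3,7-dien-1-yl]-2-methyloxiran-2-yl]-2-[(4,4,5,5-tetramethyl-1,3,2-dioxaborolan-2-yl)methyl]pent-2-enoate | O=C/C=C(\C)CC/C=C(\C)CC[C@H]1O[C@]1(C)[C@H](OC(C)=O)C/C=C(\CB2OC(C)(C)C(C)(C)O2)C(=O)OC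
F3 | step 8 | methyl 2-[(1S,2S,3E,7E,11R,12S,13R)-13-acetoxy-11,12-epoxy-4,8,12-trimethyl-2-[(4,4,5,5-tetramethyl-1,3,2-dioxaborolan-2-yl)oxy]cyclotetradeca-3,7-dien-1-yl]prop-2-enoate | COC(=O)C(=C)[C@H]1[C@@H](OB3OC(C)(C)C(C)(C)O3)/C=C(\C)CC/C=C(\C)CC[C@H]2O[C@]2(C)[C@H](OC(C)=O)C1
F4 | step 2 | (2E,6E,10E,12S)-12-hydroxy-3,7,11-trimethylpentadeca-2,6,10,14-tetraen-1-yl acetate | CC(=O)OC/C=C(\C)CC/C=C(\C)CC/C=C(\C)[C@@H](O)CC=C
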